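# Proposed total synthesis of CNP0303209.1 (25) by photo-Wolff benzannulation of ring B onto a ring A siloxyalkyne

## The problem

The target 25 consists of two fully substituted, phloroglucinol-type benzene rings joined by one methylene carbon. Ring A (primed numbers) is an acylphloroglucinol with the acyl group at C1′, hydroxyls at C2′ and C6′, methyl at C3′, methoxy at C4′ and the bridging CH2 at C5′. Ring B is the arene of a 2,2-dimethylchroman-4-one (chromanone numbering, ring C being the pyranone) and carries the same CH2 at C8. Neither arene retains a hydrogen, so every substituent must be placed with full positional control. An unsymmetrical methylene-bridged pair of this kind cannot be relied on to form from two different phloroglucinols and a one-carbon unit, because each partner also pairs with itself. Six phenolic oxygens occur in four different states. On ring B the oxygens at C5, C7 and C8a are nearly equivalent until ring C distinguishes them, and on ring A one oxygen (C4′) must stay methylated while its two neighbours are free. The only stereocentre is the α-carbon of the (R)-2-methylbutanoyl chain. Nothing in the achiral core can control it, so it has to come from an enantiopure acid, and because it is α to an aryl ketone it should enter late and meet neither strong base nor hot acid. The electron-rich diarylmethane is the second weak point (ipso attack by protons or electrophiles can cut the bridge), and the free polyphenol is sensitive to base and air, so the phenols should be unmasked last. The enabling feature is the strict alternation on ring B: oxygen at C5, C7 and C8a, carbon at C4a, C6 and C8, with the benzylic carbon at C8 between two oxygens and the C6 methyl para to C8a. This is the pattern a vinylketene and a siloxyalkyne assemble. The alkyne supplies C7 (silyl ether) and C8 (with its CH2Ar), the ketene supplies C8a (free OH) and C6 (methyl), and the vinyl group supplies C5 (alkyl ether) and an unsubstituted C4a for the later annulation of ring C.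

## Retrosynthesis

**Unmasking (25 from 24 from 23).** The last bonds cut are O–Si at C7 and three O–alkyl bonds: C5–OEt, C2′–OMe and C6′–OMe. The three ethers to be cleaved are exactly those ortho or peri to a carbonyl group, whereas the one to be kept (C4′–OMe) is para to the ketone. The choice among the oxygens is therefore deferred to the point where the two carbonyl groups of 23 can make it through chelation. Compound 23 has no free phenol and is far more robust than 25. The forward reactions must be a chelation-directed dealkylation that stops before the C4′ ether (giving 24) and a buffered desilylation.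

**Side chain (23 from 20 and 22).** The C1′–C(=O) bond is cut. Placing the ketone earlier would expose the stereocentre to the organolithium chemistry of the alkyne synthesis and to the light of two photochemical steps. Cut at this stage, the acyl group enters at the only aromatic C–H left in chromanone 20. The acid chloride 22 comes in one step from the chiral-pool acid 21, so the stereocentre is bought, not made. The forward acylation must be mild enough to keep the configuration of 22 and to leave the methylene bridge intact.

**Ring C (20 from 18, from 16 and 17).** Cut are O1–C2 (oxa-Michael addition) and C4–C4a (acyl transfer from O8a to C4a). Direct C-acylation of phenol 16 is rejected because 16 has two nucleophilic aromatic C–H positions, C4a and C1′, and C1′ is the more electron-rich. Tethering the acyl group to O8a as ester 18 and transferring it within a solvent cage by light confines it to C4a. The precursor 16 is simpler by ring C and five carbons and has a single free hydroxyl. The forward steps are esterification of a hindered phenol with 17, a photo-Fries shift and a base-mediated ring closure.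

**Ring B (16 from 6 and 12).** Four bonds are cut: C5–C6, C6–C7, C8–C8a and C4a–C8a. This removes the whole of ring B and leaves the small diazo ketone 12 and the ring A siloxyalkyne 6. Cuts at the methylene bridge would require coupling two complete phloroglucinols selectively. The benzannulation instead makes the diarylmethane carbon part of the alkyne and delivers the ring with all five substituents and three distinct oxygens (free OH at C8a, silyl ether at C7, ethyl ether at C5). The forward reaction must be a Wolff rearrangement to an ethoxy-substituted vinylketene and a regiodefined [2+2]/4π/6π cascade with 6.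

**Siloxyalkyne (6 from 4, from 3, from 1 and 2).** The C≡C–O unit is traced to the ester group of arylacetate 4 (one-carbon homologation to an ynolate and O-silylation). The benzylic oxygen of ketoester 3 is removed, and the aryl–carbon bond of 3 comes from acylation of the symmetrical arene 1 with 2. Because the two free positions of 1 are equivalent, the first substitution has no regiochemistry to control, and the position left over becomes C1′. The three methyl ethers survive every step up to the end.

**Diazo ketone (12 from 10, from 7 and 8).** The diazo group is traced to the only enolisable CH2 of enone 10, and the C3–C4 bond of 10 to the addition of metalated 7 to Weinreb amide 8. Both are bulk chemicals, and the vinyl ether oxygen of 7 becomes the C5 oxygen of the target.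

## Roads not taken

**Alternative 1:** Both aryl–acyl bonds, C1′–CO and C4a–C4, would be cut together. The precursor is a complete diarylmethane carrying three esters, 4-{[2,4-bis(methoxymethoxy)-3-methyl-6-(3-methylbut-2-enoyloxy)phenyl]methyl}-5-methoxy-6-methyl-1,3-phenylene bis[(2R)-2-methylbutanoate] A2. Irradiation would give, by two photo-Fries shifts, the diketone 3-hydroxy-4-{[2-hydroxy-4,6-bis(methoxymethoxy)-5-methyl-3-(3-methylbut-2-enoyl)phenyl]methyl}-5-methoxy-6-methyl-2-[(2R)-2-methylbutanoyl]phenyl (2R)-2-methylbutanoate A1.
- Merits: both acyl groups are delivered intramolecularly and without Lewis acid, so neither the site of acylation nor the acid-sensitive bridge is in question. The ring A oxygens are differentiated from the start by their esters, not by selective demethylation. In these two respects this road is better than the chosen one.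
- Weak points: the key step closes no ring and builds none of the skeleton, so the unsymmetrical, fully substituted diarylmethane (the real difficulty) must come from elsewhere. Two photochemical events must succeed in one molecule, and the first-formed ortho-hydroxyaryl ketone absorbs strongly and dissipates excitation, shading the second ester. The α-branched acyl radical can lose CO in the cage. The leftover ester of A1 must be hydrolysed by base next to the epimerisable ketone, and the acetal groups must be removed by acid from an electron-rich diarylmethane.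
- Comparison: the chosen plan borrows this reaction once (step 8), for one ester, before the ring A ketone exists. In exchange it accepts a Lewis-acid acylation (step 10) and a selective ether cleavage (step 11), against which it sets a convergent construction of ring B and the bridge from 6 and 12.

**Alternative 2:** The C1′–C2′ bond inside ring A would be cut. The precursor is 4-methoxy-3-methyl-6-[(3R)-3-methyl-2-oxopentyl]-2H-pyran-2-one A4, which an alkoxide would open to a keto-enoate whose activated CH2 acylates the ester carbon. The product is the aromatic monomer (2R)-1-(2,6-dihydroxy-4-methoxy-3-methylphenyl)-2-methylbutan-1-one A3.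
- Merits: ring A arrives with its final oxygen pattern (two free hydroxyls, one methyl ether) and with the chiral acyl group in place. No Friedel–Crafts acylation and no selective demethylation are needed, and here it is superior to the chosen plan.
- Weak points: A3 is only half of the molecule. Its free C5′ must still be joined through one carbon to a separately made, fully differentiated ring B chromanone, and this is the cross-coupling of two phloroglucinols that tends to give symmetrical dimers and bridge scrambling. The stereocentre sits next to a polyketone chain under alkoxide during the ring closure and is then carried as a free acylphloroglucinol through the coupling, so its integrity is at greater risk than in a late acylation.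
- Comparison: the chosen plan has to set against the elegance of A3 that it solves the bridge and ring B in one step and never handles a free phloroglucinol before the end.

**Alternative 3:** The same kind of benzannulation would be used in the opposite sense, to build ring A (bonds C5′–C6′, C3′–C4′ and C1′–C6′). Thermal opening of 3-ethoxy-2-methylcyclobut-2-en-1-one A6 gives the vinylketene 13. It would add to the methoxyalkyne 5,7-bis(benzyloxy)-8-(3-methoxyprop-2-yn-1-yl)-2,2,6-trimethylchroman-4-one A7 to give 5,7-bis(benzyloxy)-8-[(4-ethoxy-6-hydroxy-2-methoxy-3-methylphenyl)methyl]-2,2,6-trimethylchroman-4-one A5.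
- Merits: no light is needed. More importantly, the ring A oxygens arrive as OH, OEt and OMe, so the C4′ methyl ether never has to be distinguished from two other methyl ethers. The free C6′ hydroxyl could direct the acyl group to C1′ by an ester/Fries sequence, only one ortho ether has to be cleaved, and the benzyl groups leave by hydrogenolysis. For the end game this road is better than the chosen one.
- Weak points: the difficult ring, the hexasubstituted ring B with the C6/C8 regiochemistry of a 5,7-dioxygenated chromanone, must be made beforehand by classical substitution chemistry. A7 requires alkynyl ether synthesis with strongly basic acetylide chemistry on a molecule that already contains an enolisable ketone. A 3-alkoxycyclobutenone such as A6 is a vinylogous ester and opens only at elevated temperature, where alkynyl ethers are less tolerant than silyl ynol ethers.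
- Comparison: the chosen plan sets against the cleaner end game that its alkyne 6 comes in three steps from a cheap symmetrical arene, that its ketene precursor 12 is generated at room temperature, and that the benzannulation is spent on the ring that is hardest to make otherwise.

Key step: step 6

Assumption: the stereodescriptor of the side chain in the target corresponds to R, and (R)-2-methylbutanoic acid 21 is taken as purchasable in enantiopure form, so the configuration is carried through unchanged.

## Route

Step 1
Reactants: 1 2,4,6-trimethoxytoluene; 2 ethyl chlorooxoacetate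
Product: 3 ethyl 2-oxo-2-(2,4,6-trimethoxy-3-methylphenyl)acetate
Conditions: TiCl4, CH2Cl2, −20 → 0 °C
Reagents that add atoms: none
Why: Friedel–Crafts acylation; the two unsubstituted positions of 1 are equivalent and each lies between two methoxy groups, so one ketoester should form, and TiCl4 at low temperature is mild enough to leave the ortho methyl ethers uncleaved.

Step 2
Reactants: 3 ethyl 2-oxo-2-(2,4,6-trimethoxy-3-methylphenyl)acetate
Product: 4 ethyl 2-(2,4,6-trimethoxy-3-methylphenyl)acetate
Conditions: Et3SiH, CF3CO2H, CH2Cl2, 0 °C → rt
Reagents that add atoms: none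
Why: Ionic hydrogenation; protonation of the aryl ketone and hydride transfer from the silane, repeated through the strongly stabilised trimethoxybenzylic cation, should remove the benzylic oxygen and leave the ester untouched.

Step 3
Reactants: 4 ethyl 2-(2,4,6-trimethoxy-3-methylphenyl)acetate
Product: 6 triisopropyl{[3-(2,4,6-trimethoxy-3-methylphenyl)prop-1-yn-1-yl]oxy}silane, via lithium ynolate 5 (not isolated)
Conditions: CH2Br2, lithium 2,2,6,6-tetramethylpiperidide, THF, −78 °C; n-BuLi, −78 → 0 °C; i-Pr3SiCl, −78 °C → rt
Reagents that add atoms: dibromomethane BrCBr; triisopropylsilyl chloride CC(C)[Si](Cl)(C(C)C)C(C)C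
Why: Kowalski ester homologation stopped at the ynolate; LiCHBr2 adds to the ester, bromine–lithium exchange on the dibromo enolate triggers a 1,2-shift of the arylmethyl group to the carbenoid carbon to give ynolate 5, and the bulky silyl chloride should capture it on oxygen to give the siloxyalkyne.

Step 4
Reactants: 7 ethyl vinyl ether; 8 N-methoxy-N-methylpropanamide
Product: 10 2-ethoxypent-1-en-3-one, via 1-ethoxyvinyllithium 9 (not isolated)
Conditions: t-BuLi, THF, −78 → 0 °C; then 8, −78 → 0 °C; H2O
Reagents that add atoms: none
Why: α-Lithiation of the enol ether gives an acyl-anion equivalent whose addition to the Weinreb amide stops at the chelated tetrahedral adduct, so the enone is released only on work-up and is not attacked a second time.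

Step 5
Reactants: 10 2-ethoxypent-1-en-3-one
Product: 12 2-diazo-4-ethoxypent-4-en-3-one, via trifluoroacetyl diketone 11 (not isolated)
Conditions: LiN(SiMe3)2, THF, −78 °C; CF3CO2CH2CF3; AcOH; then MsN3, Et3N, H2O, MeCN, rt
Reagents that add atoms: methanesulfonyl azide CS(=O)(=O)N=[N+]=[N-]
Why: Detrifluoroacetylative diazo transfer; only the ethyl CH2 of 10 can be enolised, its C-trifluoroacetylation activates that carbon for diazo transfer, and the trifluoroacetyl group leaves on the sulfonamide, under conditions that should spare the enol ether.

Step 6
Reactants: 6 triisopropyl{[3-(2,4,6-trimethoxy-3-methylphenyl)prop-1-yn-1-yl]oxy}silane; 12 2-diazo-4-ethoxypent-4-en-3-one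
Product: 16 5-ethoxy-4-methyl-3-(triisopropylsilyloxy)-2-[(2,4,6-trimethoxy-3-methylphenyl)methyl]phenol, via ethoxy vinylketene 13 (not isolated), via vinylcyclobutenone 14 (not isolated), via dienylketene 15 (not isolated)
Conditions: hν (medium-pressure Hg lamp, Vycor filter), ClCH2CH2Cl, rt; then 80 °C
Reagents that add atoms: none
Why: Excitation of 12 expels N2 and the 1-ethoxyvinyl group migrates to the carbene carbon (Wolff rearrangement, forming C5–C6), giving vinylketene 13. The siloxyalkyne 6 attacks the ketene carbonyl carbon with its arylmethyl-bearing carbon, and the zwitterion collapses between the ketene α-carbon and the oxygen-bearing alkyne carbon; this polar [2+2] cycloaddition forms C8–C8a and C6–C7 and gives cyclobutenone 14. Ring 14 opens by 4π electrocyclic cleavage to dienylketene 15, which closes ring B by thermal 6π (disrotatory) electrocyclisation between the ketene carbon and the vinyl CH2 (C4a–C8a), and tautomerisation of the cyclohexadienone gives phenol 16. The closest known reaction type is the Danheiser benzannulation in its photochemical Wolff variant with siloxyalkynes; the alkoxy group on the vinylketene is the untested element. No stereocentre results, because the quaternary carbon of 14 is lost on ring opening, and that opening is reversible, so both geometries of 15 should funnel to 16. The selectivity needed is regiochemical and is fixed by polarity: the alkyne carbon β to the siloxy oxygen is the nucleophile and the ketene carbonyl carbon the electrophile, so the arylmethyl group ends ortho to the new hydroxyl (C8), the siloxy group meta (C7) and the methyl para (C6). The ethoxy group is cross-conjugated in 13 and should not lower the electrophilicity of the ketene carbon, while making the migrating vinyl group electron-rich.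

Step 7
Reactants: 16 5-ethoxy-4-methyl-3-(triisopropylsilyloxy)-2-[(2,4,6-trimethoxy-3-methylphenyl)methyl]phenol; 17 3-methylbut-2-enoyl chloride
Product: 18 5-ethoxy-4-methyl-3-(triisopropylsilyloxy)-2-[(2,4,6-trimethoxy-3-methylphenyl)methyl]phenyl 3-methylbut-2-enoate
Conditions: NaH, THF, 0 °C; then 17, 0 °C → rt
Reagents that add atoms: none
Why: O-Acylation of the preformed sodium phenoxide; avoiding amine bases keeps the acid chloride from isomerising through its vinylketene to the β,γ-unsaturated ester.

Step 8
Reactants: 18 5-ethoxy-4-methyl-3-(triisopropylsilyloxy)-2-[(2,4,6-trimethoxy-3-methylphenyl)methyl]phenyl 3-methylbut-2-enoate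
Product: 20 5-ethoxy-2,2,6-trimethyl-7-(triisopropylsilyloxy)-8-[(2,4,6-trimethoxy-3-methylphenyl)methyl]chroman-4-one, via hydroxyaryl enone 19 (not isolated)
Conditions: hν (254 nm), cyclohexane, rt; then DBU (cat.), CH2Cl2, rt
Reagents that add atoms: none
Why: Photo-Fries rearrangement followed by 6-endo oxa-Michael addition; the caged aryloxyl/acyl radical pair can recombine productively only at C4a (C8 and the para carbon C6 are substituted), so the acyl group cannot reach the free C1′ of ring A as it could in a Lewis-acid Fries reaction, and DBU then adds the C8a phenol to the β,β-dimethyl enone to close ring C.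

Step 9
Reactants: 21 (R)-2-methylbutanoic acid
Product: 22 (R)-2-methylbutanoyl chloride
Conditions: (COCl)2, DMF (cat.), CH2Cl2, 0 °C → rt
Reagents that add atoms: oxalyl chloride ClC(=O)C(=O)Cl
Why: Acid chloride formation through the catalytic chloroiminium species at or below room temperature, where the α-stereocentre of a simple branched alkanoyl chloride is retained; the volatile chloride is used as a solution.

Step 10
Reactants: 20 5-ethoxy-2,2,6-trimethyl-7-(triisopropylsilyloxy)-8-[(2,4,6-trimethoxy-3-methylphenyl)methyl]chroman-4-one; 22 (R)-2-methylbutanoyl chloride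
Product: 23 5-ethoxy-2,2,6-trimethyl-8-({2,4,6-trimethoxy-3-methyl-5-[(2R)-2-methylbutanoyl]phenyl}methyl)-7-(triisopropylsilyloxy)chroman-4-one
Conditions: TiCl4, CH2Cl2, −40 → 0 °C
Reagents that add atoms: none
Why: Friedel–Crafts acylation at C1′, the only unsubstituted aromatic position left and one activated by two ortho and one para methoxy group, while ring B is deactivated by the C4 carbonyl; low temperature and the absence of amine base should keep the acyl chloride from racemising through its ketene, so the stereocentre is transferred unchanged from 22.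

Step 11
Reactants: 23 5-ethoxy-2,2,6-trimethyl-8-({2,4,6-trimethoxy-3-methyl-5-[(2R)-2-methylbutanoyl]phenyl}methyl)-7-(triisopropylsilyloxy)chroman-4-one
Product: 24 8-({2,4-dihydroxy-6-methoxy-5-methyl-3-[(2R)-2-methylbutanoyl]phenyl}methyl)-5-hydroxy-2,2,6-trimethyl-7-(triisopropylsilyloxy)chroman-4-one
Conditions: BCl3, CH2Cl2, −78 °C → rt; then H2O
Reagents that add atoms: none
Why: Chelation-directed ether cleavage; BCl3 bound to a carbonyl oxygen delivers chloride to the alkyl group of an ether ortho or peri to that carbonyl, so the C5 ethyl ether and the C2′ and C6′ methyl ethers should be cleaved while the C4′ methyl ether (para to the ketone) and the hindered silyl ether remain.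

Step 12
Reactants: 24 8-({2,4-dihydroxy-6-methoxy-5-methyl-3-[(2R)-2-methylbutanoyl]phenyl}methyl)-5-hydroxy-2,2,6-trimethyl-7-(triisopropylsilyloxy)chroman-4-one
Product: 25 8-({2,4-dihydroxy-6-methoxy-5-methyl-3-[(2R)-2-methylbutanoyl]phenyl}methyl)-5,7-dihydroxy-2,2,6-trimethylchroman-4-one (CNP0303209.1)
Conditions: Bu4NF, AcOH, THF, 0 °C → rt
Reagents that add atoms: none
Why: Fluoride-induced cleavage of the aryl silyl ether, driven by the Si–F bond and the good phenoxide leaving group; the acetic acid buffer keeps the medium from becoming basic enough to enolise the ketone at the stereocentre or to open the chromanone.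

## Compound list

1 | 2,4,6-trimethoxytoluene | COc1cc(OC)c(C)c(OC)c1 | starting material
2 | ethyl chlorooxoacetate | CCOC(=O)C(=O)Cl | starting material
3 | ethyl 2-oxo-2-(2,4,6-trimethoxy-3-methylphenyl)acetate | CCOC(=O)C(=O)c1c(OC)cc(OC)c(C)c1OC | intermediate
4 | ethyl 2-(2,4,6-trimethoxy-3-methylphenyl)acetate | CCOC(=O)Cc1c(OC)cc(OC)c(C)c1OC | intermediate
5 | lithium 3-(2,4,6-trimethoxy-3-methylphenyl)prop-1-yn-1-olate | [Li+].[O-]C#CCc1c(OC)cc(OC)c(C)c1OC | intermediate
6 | triisopropyl{[3-(2,4,6-trimethoxy-3-methylphenyl)prop-1-yn-1-yl]oxy}silane | COc1cc(OC)c(CC#CO[Si](C(C)C)(C(C)C)C(C)C)c(OC)c1C | intermediate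
7 | ethyl vinyl ether | C=COCC | starting material
8 | N-methoxy-N-methylpropanamide | CCC(=O)N(C)OC | starting material
9 | 1-ethoxyvinyllithium | [Li]C(=C)OCC | intermediate
10 | 2-ethoxypent-1-en-3-one | C=C(OCC)C(=O)CC | intermediate
11 | 5-ethoxy-1,1,1-trifluoro-3-methylhex-5-ene-2,4-dione (racemic) | C=C(OCC)C(=O)C(C)C(=O)C(F)(F)F | intermediate
12 | 2-diazo-4-ethoxypent-4-en-3-one | C=C(OCC)C(=O)C(C)=[N+]=[N-] | intermediate
13 | 3-ethoxy-2-methylbuta-1,3-dien-1-one | O=C=C(C)C(=C)OCC | intermediate
14 | 4-(1-ethoxyethenyl)-4-methyl-3-(triisopropylsilyloxy)-2-[(2,4,6-trimethoxy-3-methylphenyl)methyl]cyclobut-2-en-1-one (racemic) | O=C1C(Cc2c(OC)cc(OC)c(C)c2OC)=C(O[Si](C(C)C)(C(C)C)C(C)C)C1(C)C(=C)OCC | intermediate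
15 | (3E)-5-ethoxy-4-methyl-3-(triisopropylsilyloxy)-2-[(2,4,6-trimethoxy-3-methylphenyl)methyl]hexa-1,3,5-trien-1-one | O=C=C(Cc1c(OC)cc(OC)c(C)c1OC)/C(O[Si](C(C)C)(C(C)C)C(C)C)=C(C)\C(=C)OCC | intermediate
16 | 5-ethoxy-4-methyl-3-(triisopropylsilyloxy)-2-[(2,4,6-trimethoxy-3-methylphenyl)methyl]phenol | CCOc1cc(O)c(Cc2c(OC)cc(OC)c(C)c2OC)c(O[Si](C(C)C)(C(C)C)C(C)C)c1C | intermediate
17 | 3-methylbut-2-enoyl chloride | CC(C)=CC(=O)Cl | starting material
18 | 5-ethoxy-4-methyl-3-(triisopropylsilyloxy)-2-[(2,4,6-trimethoxy-3-methylphenyl)methyl]phenyl 3-methylbut-2-enoate | CCOc1cc(OC(=O)C=C(C)C)c(Cc2c(OC)cc(OC)c(C)c2OC)c(O[Si](C(C)C)(C(C)C)C(C)C)c1C | intermediate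
19 | 1-{2-ethoxy-6-hydroxy-3-methyl-4-(triisopropylsilyloxy)-5-[(2,4,6-trimethoxy-3-methylphenyl)methyl]phenyl}-3-methylbut-2-en-1-one | CCOc1c(C(=O)C=C(C)C)c(O)c(Cc2c(OC)cc(OC)c(C)c2OC)c(O[Si](C(C)C)(C(C)C)C(C)C)c1C | intermediate
20 | 5-ethoxy-2,2,6-trimethyl-7-(triisopropylsilyloxy)-8-[(2,4,6-trimethoxy-3-methylphenyl)methyl]chroman-4-one | CCOc1c(C)c(O[Si](C(C)C)(C(C)C)C(C)C)c(Cc2c(OC)cc(OC)c(C)c2OC)c2OC(C)(C)CC(=O)c12 | intermediate
21 | (R)-2-methylbutanoic acid | CC[C@@H](C)C(O)=O | starting material
22 | (R)-2-methylbutanoyl chloride | CC[C@@H](C)C(=O)Cl | intermediate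
23 | 5-ethoxy-2,2,6-trimethyl-8-({2,4,6-trimethoxy-3-methyl-5-[(2R)-2-methylbutanoyl]phenyl}methyl)-7-(triisopropylsilyloxy)chroman-4-one | CC[C@@H](C)C(=O)c1c(OC)c(C)c(OC)c(Cc2c(O[Si](C(C)C)(C(C)C)C(C)C)c(C)c(OCC)c3c2OC(C)(C)CC3=O)c1OC | intermediate
24 | 8-({2,4-dihydroxy-6-methoxy-5-methyl-3-[(2R)-2-methylbutanoyl]phenyl}methyl)-5-hydroxy-2,2,6-trimethyl-7-(triisopropylsilyloxy)chroman-4-one | CC[C@@H](C)C(=O)c1c(O)c(C)c(OC)c(Cc2c(O[Si](C(C)C)(C(C)C)C(C)C)c(C)c(O)c3c2OC(C)(C)CC3=O)c1O | intermediate
25 | 8-({2,4-dihydroxy-6-methoxy-5-methyl-3-[(2R)-2-methylbutanoyl]phenyl}methyl)-5,7-dihydroxy-2,2,6-trimethylchroman-4-one | CC[C@@H](C)C(=O)c1c(O)c(C)c(OC)c(Cc2c(O)c(C)c(O)c3c2OC(C)(C)CC3=O)c1O | target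

## Step count and least certain steps

Total: 12 steps. Longest linear sequence: 9 steps (steps 1, 2, 3, 6, 7, 8, 10, 11, 12). Steps 4 and 5 (diazo ketone) and step 9 (acid chloride) are side branches.

**Step 6 (key step).**
- What may go wrong: the photogenerated carbene may undergo a 1,2-hydrogen shift from its methyl group instead of the Wolff migration. The electron-rich ethoxy vinylketene may dimerise. The zwitterion from ketene and alkyne may close through the enol-ether terminus instead of the α-carbon, which would scramble the substitution pattern. The trimethoxyarene of 6 competes for light.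
- Fallback: generate the same vinylketene thermally. The fallback sets out from 6 and returns at 16. 1-Ethoxyprop-1-yne and dichloroketene (Cl3CCOCl, zinc–copper couple) would give 4,4-dichloro-3-ethoxy-2-methylcyclobut-2-en-1-one F1. Zinc in AcOH with TMEDA would remove the chlorines to give 3-ethoxy-2-methylcyclobut-2-en-1-one F2. Heating F2 with 6 in toluene or xylene would open it by 4π cleavage to 13, which continues through 14 and 15 to 16 without light.

**Step 3.**
- What may go wrong: deprotonation of the arylacetate α-CH2 by the carbenoid or amide base may outrun addition to the ester carbonyl, and the ynolate may be silylated on carbon to a silylketene.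
- Fallback: reach the ynolate by oxidation of an acetylide. The fallback sets out from 4 and returns at 6. Reduction of 4 with i-Bu2AlH at −78 °C would give 2-(2,4,6-trimethoxy-3-methylphenyl)acetaldehyde F3. Ohira–Bestmann homologation (K2CO3, MeOH) would give 1,3,5-trimethoxy-2-methyl-4-(prop-2-yn-1-yl)benzene F4. Lithiation of F4 with n-BuLi, oxidation of the acetylide with LiOOt-Bu to ynolate 5 and capture with i-Pr3SiOTf would give 6.

**Step 8.**
- What may go wrong: the radical pair may escape the cage and return phenol 16. The senecioate may photodeconjugate to the β,γ-unsaturated ester. The ortho-hydroxyaryl ketone product acts as an inner filter that stops conversion early.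
- Fallback: build ring C by a propargyl ether Claisen route. It sets out from 16 and returns at 20. Alkylation of 16 with 3-chloro-3-methylbut-1-yne (K2CO3, KI, acetone) would give triisopropyl{3-ethoxy-2-methyl-5-[(2-methylbut-3-yn-2-yl)oxy]-6-[(2,4,6-trimethoxy-3-methylphenyl)methyl]phenoxy}silane F5. Heating in N,N-diethylaniline would give, by Claisen rearrangement and cyclisation at the only free ortho carbon, 5-ethoxy-2,2,6-trimethyl-7-(triisopropylsilyloxy)-8-[(2,4,6-trimethoxy-3-methylphenyl)methyl]-2H-chromene F6. Mukaiyama hydration (Co(acac)2, PhSiH3, O2) would place the hydroxyl at the benzylic carbon to give racemic 5-ethoxy-2,2,6-trimethyl-7-(triisopropylsilyloxy)-8-[(2,4,6-trimethoxy-3-methylphenyl)methyl]chroman-4-ol F7. Dess–Martin oxidation would give 20.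

**Step 10.**
- What may go wrong: the configuration may erode through ketene or enol formation from 22 under the Lewis acid. Ipso attack at C5′ may cut the methylene bridge. Acylation at the crowded C1′ may be sluggish.
- Fallback: introduce the ketone by directed metalation before ring C is made. It sets out from 16 (and 22) and returns at 23. Acid chloride 22 and N,O-dimethylhydroxylamine hydrochloride with pyridine would give (2R)-N-methoxy-N,2-dimethylbutanamide F8. Treatment of 16 with n-BuLi (phenoxide formation, then lithiation at C1′ between two methoxy groups) and addition of F8 would give (2R)-1-(3-{[4-ethoxy-6-hydroxy-3-methyl-2-(triisopropylsilyloxy)phenyl]methyl}-2,4,6-trimethoxy-5-methylphenyl)-2-methylbutan-1-one F9. Acylation with 17 as in step 7 would give 5-ethoxy-4-methyl-3-(triisopropylsilyloxy)-2-({2,4,6-trimethoxy-3-methyl-5-[(2R)-2-methylbutanoyl]phenyl}methyl)phenyl 3-methylbut-2-enoate F10. Irradiation as in step 8 would give (2R)-1-[3-({4-ethoxy-2-hydroxy-5-methyl-3-(3-methylbut-2-enoyl)-6-(triisopropylsilyloxy)phenyl}methyl)-2,4,6-trimethoxy-5-methylphenyl]-2-methylbutan-1-one F11, which DBU would close to 23. The price is that the ring A ketone is then present during the photochemical step.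

**Step 11.**
- What may go wrong: after the first ring A ether is cleaved the carbonyl is tied up in a boron chelate, so cleavage of the second ortho methyl ether may stall. Forcing it may cost the C4′ methyl ether, which is twisted out of conjugation by its two neighbours, or open the bridge.
- Fallback: cleave all ethers and re-methylate selectively. It sets out from 23 and returns at 24. BBr3 in CH2Cl2 (−78 → 0 °C) would cleave all four alkyl ethers to give 5-hydroxy-2,2,6-trimethyl-8-({2,4,6-trihydroxy-3-methyl-5-[(2R)-2-methylbutanoyl]phenyl}methyl)-7-(triisopropylsilyloxy)chroman-4-one F12. One equivalent of MeI with K2CO3 in acetone should methylate the C4′ hydroxyl, the only one not hydrogen-bonded to a carbonyl and not silylated, to give 24.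

## Further compounds

F1 | step 6 | 4,4-dichloro-3-ethoxy-2-methylcyclobut-2-en-1-one | CCOC1=C(C)C(=O)C1(Cl)Cl
F2 | step 6 | 3-ethoxy-2-methylcyclobut-2-en-1-one | CCOC1=C(C)C(=O)C1
F3 | step 3 | 2-(2,4,6-trimethoxy-3-methylphenyl)acetaldehyde | O=CCc1c(OC)cc(OC)c(C)c1OC
F4 | step 3 | 1,3,5-trimethoxy-2-methyl-4-(prop-2-yn-1-yl)benzene | C#CCc1c(OC)cc(OC)c(C)c1OC
F5 | step 8 | triisopropyl{3-ethoxy-2-methyl-5-[(2-methylbut-3-yn-2-yl)oxy]-6-[(2,4,6-trimethoxy-3-methylphenyl)methyl]phenoxy}silane | CCOc1cc(OC(C)(C)C#C)c(Cc2c(OC)cc(OC)c(C)c2OC)c(O[Si](C(C)C)(C(C)C)C(C)C)c1C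
F6 | step 8 | 5-ethoxy-2,2,6-trimethyl-7-(triisopropylsilyloxy)-8-[(2,4,6-trimethoxy-3-methylphenyl)methyl]-2H-chromene | CCOc1c(C)c(O[Si](C(C)C)(C(C)C)C(C)C)c(Cc2c(OC)cc(OC)c(C)c2OC)c2OC(C)(C)C=Cc12
F7 | step 8 | racemic 5-ethoxy-2,2,6-trimethyl-7-(triisopropylsilyloxy)-8-[(2,4,6-trimethoxy-3-methylphenyl)methyl]chroman-4-ol | CCOc1c(C)c(O[Si](C(C)C)(C(C)C)C(C)C)c(Cc2c(OC)cc(OC)c(C)c2OC)c2OC(C)(C)CC(O)c12
F8 | step 10 | (2R)-N-methoxy-N,2-dimethylbutanamide | CC[C@@H](C)C(=O)N(C)OC
F9 | step 10 | (2R)-1-(3-{[4-ethoxy-6-hydroxy-3-methyl-2-(triisopropylsilyloxy)phenyl]methyl}-2,4,6-trimethoxy-5-methylphenyl)-2-methylbutan-1-one | CC[C@@H](C)C(=O)c1c(OC)c(C)c(OC)c(Cc2c(O[Si](C(C)C)(C(C)C)C(C)C)c(C)c(OCC)cc2O)c1OC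
F10 | step 10 | 5-ethoxy-4-methyl-3-(triisopropylsilyloxy)-2-({2,4,6-trimethoxy-3-methyl-5-[(2R)-2-methylbutanoyl]phenyl}methyl)phenyl 3-methylbut-2-enoate | CC[C@@H](C)C(=O)c1c(OC)c(C)c(OC)c(Cc2c(O[Si](C(C)C)(C(C)C)C(C)C)c(C)c(OCC)cc2OC(=O)C=C(C)C)c1OC
F11 | step 10 | (2R)-1-[3-({4-ethoxy-2-hydroxy-5-methyl-3-(3-methylbut-2-enoyl)-6-(triisopropylsilyloxy)phenyl}methyl)-2,4,6-trimethoxy-5-methylphenyl]-2-methylbutan-1-one | CC[C@@H](C)C(=O)c1c(OC)c(C)c(OC)c(Cc2c(O[Si](C(C)C)(C(C)C)C(C)C)c(C)c(OCC)c(C(=O)C=C(C)C)c2O)c1OC
F12 | step 11 | 5-hydroxy-2,2,6-trimethyl-8-({2,4,6-trihydroxy-3-methyl-5-[(2R)-2-methylbutanoyl]phenyl}methyl)-7-(triisopropylsilyloxy)chroman-4-one | CC[C@@H](C)C(=O)c1c(O)c(C)c(O)c(Cc2c(O[Si](C(C)C)(C(C)C)C(C)C)c(C)c(O)c3c2OC(C)(C)CC3=O)c1O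
A1 | alternative 1 | 3-hydroxy-4-{[2-hydroxy-4,6-bis(methoxymethoxy)-5-methyl-3-(3-methylbut-2-enoyl)phenyl]methyl}-5-methoxy-6-methyl-2-[(2R)-2-methylbutanoyl]phenyl (2R)-2-methylbutanoate | CC[C@@H](C)C(=O)c1c(O)c(Cc2c(O)c(C(=O)C=C(C)C)c(OCOC)c(C)c2OCOC)c(OC)c(C)c1OC(=O)[C@H](C)CC
A2 | alternative 1 | 4-{[2,4-bis(methoxymethoxy)-3-methyl-6-(3-methylbut-2-enoyloxy)phenyl]methyl}-5-methoxy-6-methyl-1,3-phenylene bis[(2R)-2-methylbutanoate] | CC[C@@H](C)C(=O)Oc1cc(OC(=O)[C@H](C)CC)c(C)c(OC)c1Cc1c(OC(=O)C=C(C)C)cc(OCOC)c(C)c1OCOC
A3 | alternative 2 | (2R)-1-(2,6-dihydroxy-4-methoxy-3-methylphenyl)-2-methylbutan-1-one | CC[C@@H](C)C(=O)c1c(O)cc(OC)c(C)c1O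
A4 | alternative 2 | 4-methoxy-3-methyl-6-[(3R)-3-methyl-2-oxopentyl]-2H-pyran-2-one | CC[C@@H](C)C(=O)CC1=CC(OC)=C(C)C(=O)O1
A5 | alternative 3 | 5,7-bis(benzyloxy)-8-[(4-ethoxy-6-hydroxy-2-methoxy-3-methylphenyl)methyl]-2,2,6-trimethylchroman-4-one | CCOc1cc(O)c(Cc2c(OCc3ccccc3)c(C)c(OCc3ccccc3)c3C(=O)CC(C)(C)Oc23)c(OC)c1C
A6 | alternative 3 | 3-ethoxy-2-methylcyclobut-2-en-1-one | CCOC1=C(C)C(=O)C1
A7 | alternative 3 | 5,7-bis(benzyloxy)-8-(3-methoxyprop-2-yn-1-yl)-2,2,6-trimethylchroman-4-one | COC#CCc1c(OCc2ccccc2)c(C)c(OCc2ccccc2)c2C(=O)CC(C)(C)Oc12
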